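## Retrosynthetic overview

1. The only ring formed is the dihydropyranone, closed last: acid unmasks the 2'-OH of an (αR,βS)-epoxychalcone, which opens the epoxide at the benzylic carbon with inversion, giving the 2,3-trans (2R,3R) product.
2. The epoxide comes from Juliá–Colonna epoxidation of an E-chalcone, itself from Claisen–Schmidt union of an A-ring acetophenone and 2,4-bis(MOM-oxy)benzaldehyde (from resorcinol).
3. The acetophenone comes from directed ortho-metalation (DoM) and acetylation of a C2-symmetric 2-alkyl-5-methoxy-1,3-bis(MOM-oxy)benzene.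
4. The aryl–CH2 bond is made by Pd-catalysed sp2–sp3 Negishi coupling of an aryl iodide (resorcinol → Ir C–H borylation/oxidation → DoM/iodination) with a chiral alkylzinc.
5. The side-chain stereocentre is set by a Cu-catalysed enantioselective SN2′ allyl–alkyl coupling between a prenol-derived (E)-allyl chloride and the B-alkyl-9-BBN from 2-methylbut-3-en-2-ol.

Assumptions: the target is taken exactly as drawn, i.e. (2R,3R)-trans-dihydroflavonol with an (R) side-chain stereocentre. In Step 11 the ligand antipode that delivers the (S)-product must be fixed by a calibration run.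

## Route

**Step 1**
Reactants: 1 resorcinol
Product: 2 1,3-bis(methoxymethoxy)benzene
Conditions: MOMCl (2.5 eq), i-Pr2NEt, CH2Cl2, 0 °C → rt
Reagents that add atoms: chloromethyl methyl ether, COCCl
Why: Standard phenol O-alkylation (Williamson-type acetal formation); MOM later serves as the ortho-directing group.

**Step 2**
Reactants: 2
Product: 3 3,5-bis(methoxymethoxy)phenol
Conditions: [Ir(OMe)(cod)]2 (1 mol %), dtbpy (2 mol %), B2pin2, THF, 80 °C; then aq. NaOH/H2O2, 0 °C (one pot)
Reagents that add atoms: hydrogen peroxide, OO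
Why: Sterically controlled Ir-catalysed C–H borylation of a 1,3-disubstituted arene occurs only at C5, and oxidation of the C–B bond gives the phloroglucinol oxygenation pattern.

**Step 3**
Reactants: 3
Product: 4 1-methoxy-3,5-bis(methoxymethoxy)benzene
Conditions: MeI, K2CO3, acetone, reflux
Reagents that add atoms: iodomethane, CI
Why: Williamson methylation of the single free phenol installs the future 5-OMe.

**Step 4**
Reactants: 4
Product: 5 2-iodo-5-methoxy-1,3-bis(methoxymethoxy)benzene
Conditions: n-BuLi, THF, 0 °C, 1 h; then I2, −78 °C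
Reagents that add atoms: iodine, II
Why: Directed ortho-metalation occurs at the position flanked by the two OMOM groups (strongest cooperative directors), and iodine quench gives the coupling handle.

**Step 5**
Reactants: 1 resorcinol
Product: 6 2,4-dihydroxybenzaldehyde
Conditions: POCl3, DMF, MeCN, −15 °C → rt; then H2O, 50 °C
Reagents that add atoms: N,N-dimethylformamide, CN(C)C=O; water, O
Why: Vilsmeier–Haack formylation of resorcinol goes para to one OH and ortho to the other.

**Step 6**
Reactants: 6
Product: 7 2,4-bis(methoxymethoxy)benzaldehyde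
Conditions: MOMCl, i-Pr2NEt, CH2Cl2, 0 °C → reflux
Reagents that add atoms: chloromethyl methyl ether, COCCl
Why: Phenol protection (acetal formation) compatible with the later basic aldol and epoxidation.

**Step 7**
Reactants: 8 prenol (3-methylbut-2-en-1-ol)
Product: 9 prenyl 4-methoxybenzyl ether
Conditions: NaH, PMBCl, TBAI (cat.), THF/DMF, 0 °C → rt
Reagents that add atoms: 4-methoxybenzyl chloride, COc1ccc(CCl)cc1
Why: Williamson etherification; PMB is removable later by DDQ without touching the silyl ether.

**Step 8**
Reactants: 9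
Product: 10 (2E)-4-[(4-methoxybenzyl)oxy]-2-methylbut-2-en-1-ol
Conditions: SeO2 (0.5 eq), t-BuOOH, salicylic acid (cat.), CH2Cl2, rt; then NaBH4, MeOH, 0 °C
Reagents that add atoms: selenium dioxide, O=[Se]=O
Why: Riley/Sharpless allylic oxidation (ene/[2,3]) hydroxylates the E-methyl group of the trisubstituted alkene selectively; borohydride returns any over-oxidised enal to the alcohol.

**Step 9**
Reactants: 10
Product: 11 (2E)-1-chloro-4-[(4-methoxybenzyl)oxy]-2-methylbut-2-ene
Conditions: MsCl, 2,4,6-collidine, LiCl, DMF, 0 °C
Reagents that add atoms: lithium chloride, [Li+].[Cl-]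
Why: In situ mesylation and SN2 chloride displacement (Meyers allylic chlorination) preserves the E geometry.

**Step 10**
Reactants: 12 2-methylbut-3-en-2-ol
Product: 13 triethyl[(2-methylbut-3-en-2-yl)oxy]silane
Conditions: TESOTf, 2,6-lutidine, CH2Cl2, −78 → 0 °C
Reagents that add atoms: triethylsilyl triflate, CC[Si](CC)(CC)OS(=O)(=O)C(F)(F)F
Why: Silylation of the tertiary alcohol with the reactive triflate; TES survives base and organolithiums and falls off in the final acid step.

**Step 11**
Reactants: 11 and 13
Product: 14 1-methoxy-4-({[(2S)-5-methyl-2-(prop-1-en-2-yl)-5-(triethylsilyloxy)hexyl]oxy}methyl)benzene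
Conditions: 13 (1.05 eq per B–H), (9-BBN-H)2, THF, 60 °C; then CuOTf·(toluene)0.5 (10 mol %), DTBM-SEGPHOS (11 mol %, antipode giving (S)-14), KOMe, 11, 1,4-dioxane/CH2Cl2, 25 °C
Reagents that add atoms: none
Why: Proposed new method: anti-Markovnikov hydroboration gives the B-alkyl-9-BBN, whose methoxide borate transmetalates to the chiral bisphosphine–Cu(I) to form L*Cu–alkyl; this attacks the γ-CH of the β-methyl E-allyl chloride anti to chloride (SN2′ oxidative addition/reductive elimination, or carbocupration/β-Cl elimination), the ligand selecting the enantioface so that the new C–C bond, the (S) stereocentre and the isopropenyl group arise together; the closest known reactions are the Cu-catalysed enantioselective γ-selective coupling of alkyl-9-BBN reagents with Z-γ-monosubstituted allyl chlorides and the Cu/phosphoramidite SN2′ alkylation of β-substituted allyl chlorides with Grignard reagents, and as far as I know the alkylborane variant has not been shown on an E, β-methyl, γ-oxymethyl substrate.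

**Step 12**
Reactants: 14
Product: 15 (2S)-5-methyl-2-(prop-1-en-2-yl)-5-[(triethylsilyl)oxy]hexan-1-ol
Conditions: DDQ, CH2Cl2/pH 7 buffer (10:1), 0 °C
Reagents that add atoms: none
Why: Oxidative PMB cleavage under buffered conditions leaves the TES ether and the 1,1-disubstituted alkene intact; the stereocentre is not involved.

**Step 13**
Reactants: 15
Product: 16 (2S)-1-iodo-5-methyl-2-(prop-1-en-2-yl)-5-[(triethylsilyl)oxy]hexane
Conditions: I2, PPh3, imidazole, CH2Cl2, 0 °C → rt
Reagents that add atoms: iodine, II
Why: Appel iodination of the primary alcohol at a carbon adjacent to the stereocentre, so no epimerisation is possible.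

**Step 14**
Reactants: 16 and 5
Product: 17 5-methoxy-1,3-bis(methoxymethoxy)-2-[(2R)-5-methyl-2-(prop-1-en-2-yl)-5-(triethylsilyloxy)hexyl]benzene
Conditions: 16, t-BuLi (2.1 eq), Et2O, −78 °C; ZnCl2 (THF), −78 °C → rt; then 5, Pd(OAc)2 (4 mol %), CPhos (8 mol %), THF/toluene, rt → 50 °C
Reagents that add atoms: none
Why: Low-temperature I/Li exchange and transmetalation give the alkylzinc without radical rearrangement of the homoallyl unit, and Negishi coupling with a bulky biarylphosphine (fast reductive elimination over β-H elimination) forms the aryl–CH2 bond; the descriptor changes from S to R only because the CIP priorities change.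

**Step 15**
Reactants: 17 and 18 N-methoxy-N-methylacetamide
Product: 19 1-{6-methoxy-2,4-bis(methoxymethoxy)-3-[(2R)-5-methyl-2-(prop-1-en-2-yl)-5-(triethylsilyloxy)hexyl]phenyl}ethan-1-one
Conditions: n-BuLi, TMEDA, THF, 0 °C, 1 h; then 18, −78 → 0 °C; aq. NH4Cl
Reagents that add atoms: none
Why: Directed ortho-metalation at one of the two equivalent ring positions flanked by OMOM and OMe, then Weinreb ketone synthesis (the stable chelate prevents over-addition), gives the required Ac/OMOM/alkyl/OMOM/H/OMe pattern.

**Step 16**
Reactants: 19 and 7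
Product: 20 (2E)-3-[2,4-bis(methoxymethoxy)phenyl]-1-{6-methoxy-2,4-bis(methoxymethoxy)-3-[(2R)-5-methyl-2-(prop-1-en-2-yl)-5-(triethylsilyloxy)hexyl]phenyl}prop-2-en-1-one
Conditions: KOH (50 % aq.), EtOH, rt, 24–48 h
Reagents that add atoms: none
Why: Claisen–Schmidt aldol condensation gives the thermodynamic E-chalcone; MOM ethers and the hindered tertiary TES ether tolerate base.

**Step 17**
Reactants: 20
Product: 21 {(2R,3S)-3-[2,4-bis(methoxymethoxy)phenyl]oxiran-2-yl}{6-methoxy-2,4-bis(methoxymethoxy)-3-[(2R)-5-methyl-2-(prop-1-en-2-yl)-5-(triethylsilyloxy)hexyl]phenyl}methanone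
Conditions: immobilised poly-L-leucine, urea·H2O2, DBU, THF, rt
Reagents that add atoms: hydrogen peroxide (as urea adduct), OO
Why: Juliá–Colonna (Weitz–Scheffer-type) nucleophilic epoxidation touches only the enone, not the isopropenyl group, and poly-L-leucine gives the (αR,βS) trans-epoxide under catalyst control.

**Step 18**
Reactants: 21
Product: 22 (2R,3R)-2-(2,4-dihydroxyphenyl)-3,7-dihydroxy-8-[(2R)-5-hydroxy-5-methyl-2-(prop-1-en-2-yl)hexyl]-5-methoxy-2,3-dihydro-4H-chromen-4-one (target)
Conditions: HCl (about 1.5 M) in MeOH/THF, 0 → 40 °C, monitored; NaHCO3 quench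
Reagents that add atoms: none
Why: Acid removes the four phenolic MOM groups and the TES ether, and the freed 2'-OH opens the epoxide at the benzylic carbon (6-membered ring closure) with inversion, so Cα(R) is retained as C3(R) and Cβ(S) becomes C2(R); trans is also the thermodynamic isomer if the opening has SN1 character.

## Compound list

1 | resorcinol | Oc1cccc(O)c1 | starting material
2 | 1,3-bis(methoxymethoxy)benzene | COCOc1cccc(OCOC)c1 | intermediate
3 | 3,5-bis(methoxymethoxy)phenol | COCOc1cc(O)cc(OCOC)c1 | intermediate
4 | 1-methoxy-3,5-bis(methoxymethoxy)benzene | COCOc1cc(OC)cc(OCOC)c1 | intermediate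
5 | 2-iodo-5-methoxy-1,3-bis(methoxymethoxy)benzene | COCOc1cc(OC)cc(OCOC)c1I | intermediate
6 | 2,4-dihydroxybenzaldehyde | O=Cc1ccc(O)cc1O | intermediate
7 | 2,4-bis(methoxymethoxy)benzaldehyde | COCOc1ccc(C=O)c(OCOC)c1 | intermediate
8 | prenol (3-methylbut-2-en-1-ol) | CC(C)=CCO | starting material
9 | prenyl 4-methoxybenzyl ether | CC(C)=CCOCc1ccc(OC)cc1 | intermediate
10 | (2E)-4-[(4-methoxybenzyl)oxy]-2-methylbut-2-en-1-ol | COc1ccc(COC/C=C(\C)CO)cc1 | intermediate
11 | (2E)-1-chloro-4-[(4-methoxybenzyl)oxy]-2-methylbut-2-ene | COc1ccc(COC/C=C(\C)CCl)cc1 | intermediate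
12 | 2-methylbut-3-en-2-ol | C=CC(C)(C)O | starting material
13 | triethyl[(2-methylbut-3-en-2-yl)oxy]silane | C=CC(C)(C)O[Si](CC)(CC)CC | intermediate
14 | PMB ether of (2S)-5-methyl-2-(prop-1-en-2-yl)-5-(triethylsilyloxy)hexan-1-ol | C=C(C)[C@H](CCC(C)(C)O[Si](CC)(CC)CC)COCc1ccc(OC)cc1 | intermediate
15 | (2S)-5-methyl-2-(prop-1-en-2-yl)-5-[(triethylsilyl)oxy]hexan-1-ol | C=C(C)[C@H](CCC(C)(C)O[Si](CC)(CC)CC)CO | intermediate
16 | (2S)-1-iodo-5-methyl-2-(prop-1-en-2-yl)-5-[(triethylsilyl)oxy]hexane | C=C(C)[C@H](CCC(C)(C)O[Si](CC)(CC)CC)CI | intermediate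
17 | 5-methoxy-1,3-bis(methoxymethoxy)-2-[(2R)-5-methyl-2-(prop-1-en-2-yl)-5-(triethylsilyloxy)hexyl]benzene | C=C(C)[C@H](CCC(C)(C)O[Si](CC)(CC)CC)Cc1c(OCOC)cc(OC)cc1OCOC | intermediate
18 | N-methoxy-N-methylacetamide | CC(=O)N(C)OC | starting material
19 | 1-{6-methoxy-2,4-bis(methoxymethoxy)-3-[(2R)-side chain]phenyl}ethan-1-one | C=C(C)[C@H](CCC(C)(C)O[Si](CC)(CC)CC)Cc1c(OCOC)cc(OC)c(C(C)=O)c1OCOC | intermediate
20 | (E)-chalcone from 19 and 7 | C=C(C)[C@H](CCC(C)(C)O[Si](CC)(CC)CC)Cc1c(OCOC)cc(OC)c(C(=O)/C=C/c2ccc(OCOC)cc2OCOC)c1OCOC | intermediate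
21 | (2R,3S)-epoxychalcone (αR,βS) | C=C(C)[C@H](CCC(C)(C)O[Si](CC)(CC)CC)Cc1c(OCOC)cc(OC)c(C(=O)[C@@H]2O[C@H]2c3ccc(OCOC)cc3OCOC)c1OCOC | intermediate
22 | (2R,3R)-2-(2,4-dihydroxyphenyl)-3,7-dihydroxy-8-[(2R)-5-hydroxy-5-methyl-2-(prop-1-en-2-yl)hexyl]-5-methoxychroman-4-one | C=C(C)[C@H](CCC(C)(C)O)Cc1c(O)cc(OC)c2c1O[C@H](c1ccc(O)cc1O)[C@@H](O)C2=O | target

## Summary

Total step count: 18.

Longest linear sequence: 11 steps (7, 8, 9, 11, 12, 13, 14, 15, 16, 17, 18, from prenol), which is 61 % of the total. The other branches are 1–4 (A ring), 5–6 (B ring) and 10 (alkene partner).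

Steps most likely to fail:

1. **Step 11 (proposed new Cu-catalysed enantioselective SN2′ alkylborane coupling).** Risks are α/γ regioselectivity and ee on an E, β-methyl substrate. Fallback (known chemistry): Evans-auxiliary route, i.e. deconjugative α-prenylation of the N-(3-methylbut-2-enoyl)oxazolidinone dienolate (the established lavandulol synthesis), then LiBH4 to (S)-lavandulol. Epoxidise the trisubstituted alkene selectively (mCPBA, low temperature), open with LiAlH4 to the tertiary alcohol, then iodinate the primary alcohol (I2/PPh3) and protect with TESOTf to reach 16.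

2. **Step 14 (Negishi coupling at an aryl iodide flanked by two OMOM groups with a β-branched alkylzinc).** Risks are slow coupling, β-H elimination and protodehalogenation. Fallback: build the chain on the ring instead. Lithiate 4 and prenylate (CuI, prenyl bromide), oxidise with SeO2/t-BuOOH and chlorinate to the aryl-bound (E)-allyl chloride, then install the C3''–C6'' unit by Cu/phosphoramidite-catalysed SN2′ alkylation with the Grignard reagent of 4-bromo-2-methylbutan-2-ol TES ether, giving 17 without any sp2–sp3 cross-coupling.

3. **Step 18 (one-pot global deprotection and epoxide cyclisation).** Risks are aurone or isoflavone-type rearrangement products, methanol trapping at the benzylic carbon, and acid damage to the isopropenyl/tertiary alcohol unit. Fallback: change the ring-closure logic. Remove the MOM groups at the chalcone stage (20, which has no epoxide), cyclise to the (2S)-flavanone by oxa-Michael addition (chiral base or thiourea catalysis, or separation), silylate the phenols, then hydroxylate the C3 enolate trans to the aryl group with Davis oxaziridine (inert to the isopropenyl group) and desilylate with fluoride.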